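**Plan**

1. Retrosynthesis first cuts the eight O–CH3 bonds of an octamethyl ether, then both aryl–oxygen bonds of the dihydrofurans (O1–C7a at ring A, O1'–C7a' at ring B); this opens the target to a difluoro diol and, at the ketone level, to a diketone.
2. The diketone is cut at C3–C6' (ring B), at C3'–ring E, at C3–C3a and C3'–C3a' (four ketone α-arylations) and at the styryl–C6 bond (Suzuki–Miyaura), back to two acetophenones, one bromochlorofluoroanisole that serves as ring A and as ring B, an aryl bromide and a styrylboronic acid.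
3. Feature used: in ring A and in ring B the carbon that bears the methine (C3a, C3a') lies between two oxygen-bearing carbons (C4/C7a, C4'/C7a'). C7a and C7a' are carried as C–F, so the alkoxides on C2 and C2' reach them through five-membered transition states and displace fluoride.
4. Forward: all six benzene rings are bought; the chain is joined by four α-arylations and one Suzuki coupling; both dihydrofuran rings then arise together in one twofold closure; demethylation ends the route.
5. Stereochemistry: all four centres come from one Noyori-type hydrogenation of the configurationally labile diketone under dynamic kinetic resolution (catalyst control at C2 and C2', Felkin–Anh selection of the α-epimer at C3 and C3'). The closure makes its bonds at arene carbons and keeps them, so like (R,R) becomes trans.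

Key step: step 9

Remark: atoms are numbered as in 2,3-dihydrobenzofuran, unprimed for the ring system with ring A (styryl at C6) and primed for that with ring B. Ring C is the aryl on C2, ring D the aryl on C2', ring E the aryl on C3', ring F the aryl of the styryl group. Compounds 1, 5, 7, 9 and 11 are taken to be purchasable.

**Route**

Step 1
Reactants: 1 2-fluoro-6-methoxyaniline
Product: 2 4-chloro-2-fluoro-6-methoxyaniline
Conditions: NCS, MeCN, 0 °C → rt
Reagents that add atoms: N-chlorosuccinimide, O=C1CCC(=O)N1Cl
Why: Electrophilic aromatic chlorination should go para to the amino group, the strongest director, whose two ortho positions are blocked by F and OMe; no stereocentre is formed.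

Step 2
Reactants: 2 4-chloro-2-fluoro-6-methoxyaniline
Product: 4 2-bromo-5-chloro-1-fluoro-3-methoxybenzene, via 4-chloro-2-fluoro-6-methoxybenzenediazonium bromide 3 (not isolated)
Conditions: NaNO2, 48% aq. HBr, 0 °C; then CuBr (cat.), 60 °C
Reagents that add atoms: hydrobromic acid, Br
Why: The Sandmeyer reaction should put bromine exactly on the carbon between C–F and C–OMe (the later C3a and C3a'), a site that direct bromination or lithiation of a chlorofluoroanisole would not address cleanly; no stereocentre is formed.

Step 3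
Reactants: 4 2-bromo-5-chloro-1-fluoro-3-methoxybenzene; 5 1-(2,4-dimethoxyphenyl)ethan-1-one
Product: 6 2-(4-chloro-2-fluoro-6-methoxyphenyl)-1-(2,4-dimethoxyphenyl)ethan-1-one
Conditions: Pd2(dba)3 (cat.), Xantphos, K3PO4, toluene, 80 °C
Reagents that add atoms: none
Why: In this palladium-catalysed ketone α-arylation (Buchwald–Hartwig type) oxidative addition should occur at C–Br and spare C–Cl and C–F, the flanking F and OMe should prevent a second arylation, and the weak base should keep the product enolate from attacking the fluoride; no stereocentre is formed.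

Step 4
Reactants: 6 2-(4-chloro-2-fluoro-6-methoxyphenyl)-1-(2,4-dimethoxyphenyl)ethan-1-one; 7 1-bromo-3,5-dimethoxybenzene
Product: 8 2-(4-chloro-2-fluoro-6-methoxyphenyl)-1-(2,4-dimethoxyphenyl)-2-(3,5-dimethoxyphenyl)ethan-1-one (racemic)
Conditions: Pd(dba)2 (cat.), P(tBu)3, NaOtBu, THF, 25–40 °C
Reagents that add atoms: none
Why: A second palladium-catalysed α-arylation, of the benzylic methylene of 6 with the unhindered bromide 7, should run at a temperature at which the C–Cl bond of 6 is not inserted; the new C3' centre forms as a racemate, which is accepted because this α-carbon stays configurationally labile until step 8.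

Step 5
Reactants: 4 2-bromo-5-chloro-1-fluoro-3-methoxybenzene; 9 1-(4-methoxyphenyl)ethan-1-one
Product: 10 2-(4-chloro-2-fluoro-6-methoxyphenyl)-1-(4-methoxyphenyl)ethan-1-one
Conditions: Pd2(dba)3 (cat.), Xantphos, K3PO4, toluene, 80 °C
Reagents that add atoms: none
Why: The same α-arylation as in step 3 with the second methyl ketone should work for the same reasons, so that one aryl halide is the source of ring A and of ring B; no stereocentre is formed.

Step 6
Reactants: 10 2-(4-chloro-2-fluoro-6-methoxyphenyl)-1-(4-methoxyphenyl)ethan-1-one; 11 [(E)-2-(4-methoxyphenyl)ethenyl]boronic acid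
Product: 12 2-{2-fluoro-6-methoxy-4-[(E)-2-(4-methoxyphenyl)ethenyl]phenyl}-1-(4-methoxyphenyl)ethan-1-one
Conditions: Pd(OAc)2 (cat.), SPhos, K3PO4, toluene/H2O, 90 °C
Reagents that add atoms: none
Why: Suzuki–Miyaura coupling at the aryl chloride with a dialkylbiarylphosphine ligand should install the styryl group with retention of the E geometry of the boronic acid, and the mild aqueous base should leave the ketone alone; no stereocentre is formed.

Step 7
Reactants: 12 styryl ketone (product of step 6); 8 chloro ketone (product of step 4)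
Product: 13 2-{4-[1-{2-fluoro-6-methoxy-4-[(E)-2-(4-methoxyphenyl)ethenyl]phenyl}-2-(4-methoxyphenyl)-2-oxoethyl]-2-fluoro-6-methoxyphenyl}-1-(2,4-dimethoxyphenyl)-2-(3,5-dimethoxyphenyl)ethan-1-one (difluoro diketone; stereoisomer mixture at both α-carbons)
Conditions: Pd(dba)2 (cat.), P(tBu)3, NaOtBu (2.5 equiv), toluene, 70 °C
Reagents that add atoms: none
Why: Palladium-catalysed α-arylation with an aryl chloride should join the halves at C3–C6', because the extra base removes the more acidic α-hydrogen of 8 but its fully substituted enolate cannot be arylated, so only the methylene enolate of 12 couples; the new C3 centre needs no control since both α-carbons of 13 epimerise in step 8.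

Step 8
Reactants: 13 difluoro diketone
Product: 14 (1R,2R)-2-{4-[(1R,2R)-1-{2-fluoro-6-methoxy-4-[(E)-2-(4-methoxyphenyl)ethenyl]phenyl}-2-hydroxy-2-(4-methoxyphenyl)ethyl]-2-fluoro-6-methoxyphenyl}-1-(2,4-dimethoxyphenyl)-2-(3,5-dimethoxyphenyl)ethan-1-ol (difluoro diol)
Conditions: trans-RuCl2[(S)-xylbinap][(S)-daipen] (cat.), KOtBu (substoichiometric), H2 (10 atm), iPrOH/THF, 30 °C
Reagents that add atoms: none
Why: In this Noyori-type asymmetric hydrogenation under dynamic kinetic resolution, KOtBu equilibrates both α-carbons through their enolates, the catalyst should deliver hydride to the carbonyl face that gives the R carbinols C2 and C2' (as with simple aryl ketones), and in each half it should consume the α-epimer for which this face is also the Felkin–Anh face (hydride anti to the bulky 2-fluoro-6-methoxyaryl ring), which gives the like (R,R) pairs C2/C3 and C2'/C3' while the stilbene C=C stays unreduced.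

Step 9
Reactants: 14 difluoro diol
Product: 16 (2R,3R)-3-[(2R,3R)-2-(2,4-dimethoxyphenyl)-3-(3,5-dimethoxyphenyl)-4-methoxy-2,3-dihydro-1-benzofuran-6-yl]-4-methoxy-2-(4-methoxyphenyl)-6-[(E)-2-(4-methoxyphenyl)ethenyl]-2,3-dihydro-1-benzofuran (octamethyl ether of the target), via dipotassium bis-alkoxide 15 (not isolated)
Conditions: KN(SiMe3)2 (2.5 equiv), 18-crown-6, THF, 0 → 50 °C; aq. NH4Cl
Reagents that add atoms: none
Why: KN(SiMe3)2 turns both carbinols into potassium alkoxides (15), and each alkoxide oxygen adds to the fluorine-bearing arene carbon ortho to its side chain (O1 to C7a of ring A, O1' to C7a' of ring B), after which fluoride leaves (addition–elimination, intramolecular SNAr). The closest known reaction type is the base-mediated cyclisation of 2-(2-fluoroaryl)ethanols to 2,3-dihydrobenzofurans on aryl fluorides that carry no nitro or carbonyl activation. Both dihydrofuran rings close in the same mode, by ipso-attack of oxygen on an sp2 carbon through a five-membered transition state (O1–C2–C3–C3a–C7a and its primed counterpart). No stereocentre is formed: the new bonds are made at arene carbons, so C2, C3, C2' and C3' keep the configurations set in step 8, and each like (R,R) pair becomes a trans-2,3-diaryl ring. The step needs regioselectivity between the two fluorides and chemoselectivity against retro-addition of the alkoxides; the first is secured because each oxygen can reach only the fluoride ortho to its own methine carbon, the second by the low temperature that crown-ether-activated potassium alkoxides and the inductive help of the meta-methoxy groups should allow.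

Step 10
Reactants: 16 octamethyl ether of the target
Product: 17 (2R,3R)-3-[(2R,3R)-2-(2,4-dihydroxyphenyl)-3-(3,5-dihydroxyphenyl)-4-hydroxy-2,3-dihydro-1-benzofuran-6-yl]-2-(4-hydroxyphenyl)-6-[(E)-2-(4-hydroxyphenyl)ethenyl]-2,3-dihydro-1-benzofuran-4-ol (CNP0118407.2)
Conditions: BBr3 (excess), CH2Cl2, −78 → 0 °C; then MeOH, H2O
Reagents that add atoms: none
Why: Lewis-acid cleavage of the eight aryl methyl ethers with BBr3 is the usual end of oligostilbenoid syntheses, and boron bound to the para-oxygens of rings C and D should make them poor donors and so hold back ionisation of the O1–C2 and O1'–C2' bonds; the four stereocentres and the E-alkene take no part.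

**Compound list**

1 | 2-fluoro-6-methoxyaniline | COc1cccc(F)c1N | starting material
2 | 4-chloro-2-fluoro-6-methoxyaniline | COc1cc(Cl)cc(F)c1N | intermediate
3 | 4-chloro-2-fluoro-6-methoxybenzenediazonium bromide (not isolated) | COc1cc(Cl)cc(F)c1[N+]#N.[Br-] | intermediate
4 | 2-bromo-5-chloro-1-fluoro-3-methoxybenzene | COc1cc(Cl)cc(F)c1Br | intermediate
5 | 1-(2,4-dimethoxyphenyl)ethan-1-one | CC(=O)c1ccc(OC)cc1OC | starting material
6 | 2-(4-chloro-2-fluoro-6-methoxyphenyl)-1-(2,4-dimethoxyphenyl)ethan-1-one | COc1ccc(C(=O)Cc2c(F)cc(Cl)cc2OC)c(OC)c1 | intermediate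
7 | 1-bromo-3,5-dimethoxybenzene | COc1cc(Br)cc(OC)c1 | starting material
8 | 2-(4-chloro-2-fluoro-6-methoxyphenyl)-1-(2,4-dimethoxyphenyl)-2-(3,5-dimethoxyphenyl)ethan-1-one, racemic at the labile α-carbon | COc1ccc(C(=O)C(c2cc(OC)cc(OC)c2)c2c(F)cc(Cl)cc2OC)c(OC)c1 | intermediate
9 | 1-(4-methoxyphenyl)ethan-1-one | CC(=O)c1ccc(OC)cc1 | starting material
10 | 2-(4-chloro-2-fluoro-6-methoxyphenyl)-1-(4-methoxyphenyl)ethan-1-one | COc1ccc(C(=O)Cc2c(F)cc(Cl)cc2OC)cc1 | intermediate
11 | [(E)-2-(4-methoxyphenyl)ethenyl]boronic acid | COc1ccc(/C=C/B(O)O)cc1 | starting material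
12 | 2-{2-fluoro-6-methoxy-4-[(E)-2-(4-methoxyphenyl)ethenyl]phenyl}-1-(4-methoxyphenyl)ethan-1-one | COc1ccc(/C=C/c2cc(F)c(CC(=O)c3ccc(OC)cc3)c(OC)c2)cc1 | intermediate
13 | difluoro diketone of step 7, E-alkene, both α-carbons as stereoisomer mixture | O=C(c1ccc(OC)cc1)C(c1c(F)cc(/C=C/c2ccc(OC)cc2)cc1OC)c1cc(OC)c(C(c2cc(OC)cc(OC)c2)C(=O)c2ccc(OC)cc2OC)c(F)c1 | intermediate
14 | difluoro diol of step 8, R at both carbinol carbons and at both diarylmethine carbons, E-alkene | O[C@@H](c1ccc(OC)cc1)[C@@H](c1c(F)cc(/C=C/c2ccc(OC)cc2)cc1OC)c1cc(OC)c([C@@H](c2cc(OC)cc(OC)c2)[C@@H](O)c2ccc(OC)cc2OC)c(F)c1 | intermediate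
15 | dipotassium bis-alkoxide of 14 (not isolated) | [K+].[K+].[O-][C@@H](c1ccc(OC)cc1)[C@@H](c1c(F)cc(/C=C/c2ccc(OC)cc2)cc1OC)c1cc(OC)c([C@@H](c2cc(OC)cc(OC)c2)[C@@H]([O-])c2ccc(OC)cc2OC)c(F)c1 | intermediate
16 | octamethyl ether of the target, (2R,3R,2'R,3'R), both dihydrofurans trans, E-alkene | COc1ccc(/C=C/c2cc(OC)c3c(c2)O[C@@H](c2ccc(OC)cc2)[C@@H]3c2cc(OC)c3c(c2)O[C@@H](c2ccc(OC)cc2OC)[C@@H]3c2cc(OC)cc(OC)c2)cc1 | intermediate
17 | CNP0118407.2, (2R,3R,2'R,3'R), both dihydrofurans trans, E-alkene | Oc1ccc(/C=C/c2cc(O)c3c(c2)O[C@@H](c2ccc(O)cc2)[C@@H]3c2cc(O)c3c(c2)O[C@@H](c2ccc(O)cc2O)[C@@H]3c2cc(O)cc(O)c2)cc1 | target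

**Step count and risks**

Total step count: 10. Longest linear sequence: 8 steps (1 → 2 → 4 → 6 → 8 → 13 → 14 → 16 → 17; steps 1, 2, 3, 4, 7, 8, 9, 10).

Most likely to fail, first: step 8. The catalyst may pair with the other α-epimer (hydride anti to the smaller aryl group), so that the carbinol and diarylmethine centres come out unlike. The hindered ketones may also be reduced too slowly for clean selection. Fallback: from 13, hydrogenation with the enantiomeric catalyst trans-RuCl2[(R)-xylbinap][(R)-daipen] would then give the all-unlike diol F1 (C2 and C2' S, C3 and C3' still R). Closure under the conditions of step 9 would give the cis,cis-bis(dihydrobenzofuran) F2. Acid-catalysed epimerisation at the two O-benzylic carbons (CF3CO2H, CH2Cl2, 0 °C) would follow: O1–C2 and O1'–C2' open reversibly to benzylic cations stabilised by the para-oxygens of rings C and D and re-close. This should lead to the more stable trans,trans compound 16, where the route is rejoined.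

Second: step 7. NaOtBu deprotonates the chloride 8 at its own α-carbon. The enolate slows oxidative addition, and its oxygen may displace the neighbouring fluoride to give a benzofuran. Fallback: from 12, O-silylation (Me3SiOTf, Et3N, CH2Cl2, 0 °C) would give the trimethylsilyl enol ether F3. A fluoride-activated palladium-catalysed arylation of F3 with 8 (Pd(dba)2, P(tBu)3, ZnF2, CsF, DMF, 80 °C) runs under only weakly basic conditions and returns to the route at 13.

Third: step 9. The slower of the two closures may need heating, and at that temperature the potassium alkoxides can fragment by retro-addition (aldehyde plus diarylmethyl anion), so one half may close while the other degrades. Fallback: the rings are closed one at a time with the order of events changed.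
- From 8, hydrogenation under the conditions of step 8 would give the alcohol F4.
- KN(SiMe3)2 in THF would close it to the chloro-dihydrobenzofuran F5; here the fluoride is meta to chlorine and more reactive, and the chloride no longer has an acidic C–H.
- α-Arylation of 12 with F5 (Pd(dba)2, P(tBu)3, NaOtBu, toluene, 70 °C) would give the ketone F6.
- Hydrogenation as in step 8 would give the alcohol F7, and closure under the conditions of step 9 returns to the route at 16.

Further compounds

F1 | step 8 | all-unlike difluoro diol, the C2 and C2' epimer of 14 (carbinol carbons S, diarylmethine carbons R) | O[C@H](c1ccc(OC)cc1)[C@@H](c1c(F)cc(/C=C/c2ccc(OC)cc2)cc1OC)c1cc(OC)c([C@@H](c2cc(OC)cc(OC)c2)[C@H](O)c2ccc(OC)cc2OC)c(F)c1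
F2 | step 8 | cis,cis-bis(dihydrobenzofuran), the (2S,3R,2'S,3'R) isomer of 16 | COc1ccc(/C=C/c2cc(OC)c3c(c2)O[C@H](c2ccc(OC)cc2)[C@@H]3c2cc(OC)c3c(c2)O[C@H](c2ccc(OC)cc2OC)[C@@H]3c2cc(OC)cc(OC)c2)cc1
F3 | step 7 | (Z)-trimethylsilyl enol ether of 12 | COc1ccc(/C=C/c2cc(F)c(/C=C(\O[Si](C)(C)C)c3ccc(OC)cc3)c(OC)c2)cc1
F4 | step 9 | (1R,2R)-2-(4-chloro-2-fluoro-6-methoxyphenyl)-1-(2,4-dimethoxyphenyl)-2-(3,5-dimethoxyphenyl)ethan-1-ol | O[C@@H](c1ccc(OC)cc1OC)[C@@H](c1c(F)cc(Cl)cc1OC)c1cc(OC)cc(OC)c1
F5 | step 9 | (2R,3R)-6-chloro-2-(2,4-dimethoxyphenyl)-3-(3,5-dimethoxyphenyl)-4-methoxy-2,3-dihydro-1-benzofuran | Clc1cc(OC)c2c(c1)O[C@@H](c1ccc(OC)cc1OC)[C@@H]2c1cc(OC)cc(OC)c1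
F6 | step 9 | 2-[(2R,3R)-2-(2,4-dimethoxyphenyl)-3-(3,5-dimethoxyphenyl)-4-methoxy-2,3-dihydro-1-benzofuran-6-yl]-2-{2-fluoro-6-methoxy-4-[(E)-2-(4-methoxyphenyl)ethenyl]phenyl}-1-(4-methoxyphenyl)ethan-1-one, epimer mixture at the α-carbon | O=C(c1ccc(OC)cc1)C(c1c(F)cc(/C=C/c2ccc(OC)cc2)cc1OC)c1cc(OC)c2c(c1)O[C@@H](c1ccc(OC)cc1OC)[C@@H]2c1cc(OC)cc(OC)c1
F7 | step 9 | (1R,2R)-2-[(2R,3R)-2-(2,4-dimethoxyphenyl)-3-(3,5-dimethoxyphenyl)-4-methoxy-2,3-dihydro-1-benzofuran-6-yl]-2-{2-fluoro-6-methoxy-4-[(E)-2-(4-methoxyphenyl)ethenyl]phenyl}-1-(4-methoxyphenyl)ethan-1-ol | O[C@@H](c1ccc(OC)cc1)[C@@H](c1c(F)cc(/C=C/c2ccc(OC)cc2)cc1OC)c1cc(OC)c2c(c1)O[C@@H](c1ccc(OC)cc1OC)[C@@H]2c1cc(OC)cc(OC)c1
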